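**Remark on the chemistry:** the target is read as the (2R,3R) isomer (aryl and hydroxymethyl trans on the dioxane ring) with an E double bond. Ring positions are numbered O1–C2(aryl)–C3(CH2OH)–O4–C4a–C5–C6–C7–C8–C8a throughout, also for the atoms of open-chain precursors that become these positions.

**Compound numbers:** 1 3-(benzyloxy)phenol; 2 bromoacetic acid; 3 aryloxyacetic acid; 4 (S)-4-benzyloxazolidin-2-one; 5 mixed anhydride; 6 aryloxyacetyl imide; 7 vanillin; 8 O-tosylvanillin; 9 boron enolate; 10 boron aldolate; 11 syn aldol adduct; 12 threo diol; 13 primary pivalate; 14 phenol (key-step precursor); 15 aryloxyiodane; 16 dienone; 17 benzodioxan-6-ol (key-step product); 18 aryl triflate; 19 methyl acrylate; 20 protected cinnamate; 21 target.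

## Analysis of the target

The target is a 2,3-dihydro-1,4-benzodioxine: a dioxane ring (O1, C2, C3, O4, C4a, C8a) fused to a benzene ring (ring A). C2 carries a 4-hydroxy-3-methoxyphenyl (guaiacyl) group, C3 a hydroxymethyl group and C6 an (E)-acrylic acid. C2 and C3 are the only stereocentres, both R, which places the aryl and hydroxymethyl groups trans; an open-chain threo 1-aryl-2-aryloxypropane-1,3-diol maps onto this trans ring if neither C–O bond at the stereocentres is broken. The free guaiacyl phenol para to C2 makes C2–O1 a para-hydroxybenzyl aryl ether, which can open through a quinone methide in hot alkali or acid, the more so because O1 sits para to the acrylate. The cinnamic acid and the primary alcohol must also be unveiled late. The main constitutional difficulty is ring A: O1 is para and O4 meta to the acrylate, so any route through a catechol has to tell two nearly equivalent phenols apart or it gives the 7-substituted regioisomer. The route rests on the fact that C6 is para to C8a. A hydroxyl at C6 of a ring that carries only O4 activates exactly C8a for C–O bond formation, so O1 can be delivered by the C2 hydroxyl to a C–H position. The same C6 hydroxyl then becomes the leaving group for the acrylate.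

## Retrosynthetic reasoning

**21 to 20.** The last operation removes protecting groups only. The acid, the primary alcohol and the guaiacyl phenol of 21 are carried as the methyl ester, pivalate and tosylate of 20, all cleaved by hydroxide in one operation. The groups that make 21 sensitive to base and oxidation therefore appear only at the end.

**20 to 18 and 19.** The C6–vinyl bond is cut. An E acrylate on an arene is the standard Heck product, all three side-chain carbons come from 19 at once, and the electrophile 18 is one step from phenol 17. This places a phenolic hydroxyl at C6 of 17, which is what the ring-forming step needs.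

**17 to 14 (key disconnection).** The O1–C8a aryl ether bond is cut, not the usual benzylic C2–O1 bond. Both stereocentres keep their C–O bonds, so the configuration of 14 passes unchanged into 17. Ring A of 14 is a resorcinol monoether attached through O4 only, so no catechol has to be differentiated. Forward, the C6 phenol is oxidised by a trivalent iodine reagent, the C2 hydroxyl adds to C8a, and the ring rearomatises. The step must prefer C8a over C5, must leave the guaiacyl ring alone (hence the tosylate), and must not use the primary hydroxyl, which could close an isomeric dioxane (hence the pivalate).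

**14 to 13 to 12.** These are protecting-group operations. The phenol of 14 is a benzyl ether in 13, so that acylation of 12 has to choose only between a primary and a secondary hydroxyl. Forward: selective primary pivaloylation, then hydrogenolysis.

**12 to 11 to 6 and 8.** The C2–C3 bond is cut. Both stereocentres flank it, and their threo relation is what a Z-enolate aldol gives. Diol 12 is the reduced form of imide 11, which comes from 6 and 8 with the auxiliary fixing the absolute configuration. The tosylate is placed on the aldehyde from the start because it survives every step up to the end.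

**6 to 3 and 4; 3 to 1 and 2; 8 from 7.** The O4–C3 bond is made at an achiral CH2 group by Williamson alkylation of 1 with 2. Acid 3 is joined to auxiliary 4, and 8 is the sulfonate of 7.

## Alternatives that were turned down

**Alternative 1:** cuts C2–C3 and O1–C2 in one cascade.
- Forward key step: aldehyde A1 (ring A with the acrylate ester, the O4-linked acetaldehyde and a free C8a phenol) condenses with vanillin acetate A2 under a chiral primary amine salt. The iminium ion of the resulting enal directs 6-endo addition of the phenol to C2, giving trans aldehyde A3.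
- For: it forms two bonds, the ring and both stereocentres catalytically, with the acrylate already in place.
- Against: A1 will rest largely as its cyclic hemiacetal and can self-condense. The intermediate enal is α-oxygenated and β-aryl, a poor iminium acceptor. The oxa-Michael addition is reversible, so enantiopurity at C2 is under thermodynamic threat, and C3 sits α to a formyl group.
- Comparison: in step count this alternative is clearly stronger. The chosen route takes both stereocentres from an auxiliary aldol of a well-known type and confines the untested chemistry to a step that creates no stereocentre.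

**Alternative 2:** cuts O4–C3 and C2–C3, a one-carbon ring expansion.
- Forward key step: a copper or rhodium carbene from tert-butyl diazoacetate A5 adds to the oxygen meta to the ester of benzodioxole A4. The oxonium ylide undergoes a [1,2]-Stevens shift of the acetal carbon to give diester A6.
- For: A4 is one acetalisation away from simple aromatics, and the ester biases the carbene toward the correct oxygen.
- Against: that bias is modest, so the 7-ester regioisomer is likely. The Stevens shift runs through a radical or ion pair, so absolute and trans control must come from a catalyst acting on an intermediate it no longer binds. A6 then needs two esters differentiated, one reduced to the alcohol and one homologated to the acrylic acid.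
- Comparison: the front end is shorter, but the chosen route controls configuration reliably and needs no redox adjustment at C3 or C6.

**Alternative 3:** cuts the benzylic O1–C2 bond.
- Forward key step: anhydrous acid ionises the benzylic alcohol of either C2 epimer of A7 to the para-quinone methide, and the C8a phenol adds to C2 to give trans benzodioxane A8.
- For: this is the closure closest to established chemistry for this ring system, and on certainty of ring formation it is stronger than the chosen key step. It is stereoconvergent, so only C3 has to be set, and the ring A regiochemistry is fixed by construction.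
- Against: the trans to cis ratio is an equilibrium value. The acid step runs in the presence of a dioxolane and a tert-butyl ether. Ring A must come from a differentiated catechol, and the aldehyde must still be unmasked and olefinated.
- Comparison: the chosen strategy gives trans as a consequence of the aldol, not of an equilibrium. It uses a resorcinol ether with no differentiation problem, has no acid step, and reaches the acrylate by one Heck reaction.

Key step: step 8

## Route

Step 1
Reactants: 1 3-(benzyloxy)phenol; 2 bromoacetic acid
Product: 3 2-[3-(benzyloxy)phenoxy]acetic acid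
Conditions: NaH (2.5 equiv), THF, 0 °C to reflux; then aq. HCl
Reagents that add atoms: none
Why: Williamson ether synthesis; the sodium phenoxide displaces bromide from sodium bromoacetate, whose carboxylate is not alkylated, and acidification returns the acid.

Step 2
Reactants: 3 2-[3-(benzyloxy)phenoxy]acetic acid; 4 (S)-4-benzyloxazolidin-2-one
Product: 6 (S)-4-benzyl-3-{2-[3-(benzyloxy)phenoxy]acetyl}oxazolidin-2-one, via mixed pivalic anhydride 5 (not isolated)
Conditions: PivCl, Et3N, THF, −20 °C; then 4, LiCl, −20 °C to rt
Reagents that add atoms: none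
Why: N-acylation of the oxazolidinone through a mixed anhydride; the hindered pivaloyl carbonyl of 5 steers the oxazolidinone to the aryloxyacetyl carbonyl, and the auxiliary stereocentre is not involved.

Step 3
Reactants: 7 vanillin
Product: 8 4-formyl-2-methoxyphenyl 4-methylbenzenesulfonate (O-tosylvanillin)
Conditions: TsCl, Et3N, DMAP (cat.), CH2Cl2, 0 °C to rt
Reagents that add atoms: p-toluenesulfonyl chloride, Cc1ccc(cc1)S(=O)(=O)Cl
Why: Sulfonylation of a phenol; the tosylate makes the guaiacyl ring electron-poor and non-phenolic for step 8 and withstands every step up to the final hydrolysis.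

Step 4
Reactants: 6 (S)-4-benzyl-3-{2-[3-(benzyloxy)phenoxy]acetyl}oxazolidin-2-one; 8 O-tosylvanillin
Product: 11 (S)-4-benzyl-3-{(2S,3R)-2-[3-(benzyloxy)phenoxy]-3-hydroxy-3-[3-methoxy-4-(tosyloxy)phenyl]propanoyl}oxazolidin-2-one, via dibutylboron Z-enolate 9 (not isolated), via dibutylboron aldolate 10 (not isolated)
Conditions: Bu2BOTf, iPr2NEt, CH2Cl2, −78 to 0 °C; then 8, −78 to 0 °C; then pH 7 buffer, MeOH, H2O2, 0 °C
Reagents that add atoms: none
Why: Evans syn aldol of a glycolate-type imide; soft enolisation gives Z-enolate 9, which adds to 8 through a closed chair transition state with the oxazolidinone carbonyl turned away from the enolate oxygen and the benzyl group shielding one face. This sets the future C3 (2S in the imide) and C2 (3R) together in the syn (threo) relation, and oxidative work-up frees the alcohol from 10.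

Step 5
Reactants: 11 syn aldol adduct
Product: 12 (1R,2R)-2-[3-(benzyloxy)phenoxy]-1-[3-methoxy-4-(tosyloxy)phenyl]propane-1,3-diol
Conditions: LiBH4, THF, MeOH (1 equiv), 0 °C
Reagents that add atoms: none
Why: Reductive cleavage of an N-acyloxazolidinone; hydride attacks the activated exocyclic carbonyl, the auxiliary is released, and the aryl tosylate and benzyl ether are inert; the descriptor at the aryloxy carbon changes from S to R only because the priorities change.

Step 6
Reactants: 12 threo diol
Product: 13 (2R,3R)-2-[3-(benzyloxy)phenoxy]-3-hydroxy-3-[3-methoxy-4-(tosyloxy)phenyl]propyl pivalate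
Conditions: PivCl (1.1 equiv), pyridine, CH2Cl2, −10 to 0 °C
Reagents that add atoms: pivaloyl chloride, CC(C)(C)C(=O)Cl
Why: Selective acylation of the primary hydroxyl of a 1,3-diol; the bulky acyl chloride discriminates against the secondary benzylic hydroxyl, which must stay free as the nucleophile of step 8, and a pivalate resists 1,3-acyl migration.

Step 7
Reactants: 13 primary pivalate
Product: 14 (2R,3R)-3-hydroxy-2-(3-hydroxyphenoxy)-3-[3-methoxy-4-(tosyloxy)phenyl]propyl pivalate
Conditions: H2 (1 atm), Pd/C, EtOAc, rt
Reagents that add atoms: none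
Why: Hydrogenolysis of an aryl benzyl ether; under neutral conditions the secondary benzylic alcohol, the aryl sulfonate and the pivalate should not be reduced, and no stereocentre is involved.

Step 8
Reactants: 14 phenol
Product: 17 (2R,3R)-2-[3-methoxy-4-(tosyloxy)phenyl]-3-(pivaloyloxymethyl)-2,3-dihydro-1,4-benzodioxin-6-ol, via aryloxyiodane 15 (not isolated), via 4H-dienone 16 (not isolated)
Conditions: PhI(OAc)2 (1.0 equiv, slow addition), (CF3)2CHOH, 0.01 M, −10 to 0 °C
Reagents that add atoms: none
Why: Proposed new method: PhI(OAc)2 exchanges one acetate for the phenol oxygen of 14 to give aryloxyiodane 15, and loss of iodobenzene and acetate in the ionising, non-nucleophilic solvent leaves a phenoxenium-type species with positive charge at C5, C7 and C8a. The benzylic hydroxyl on the future C2, tethered through C3 and O4 to C4a, reaches C8a over the ring face and adds there; this is a 6-endo closure onto the C4a–C8a bond with the geometry of an ortho ring-closing aromatic substitution, it gives dienone 16, and loss of the C8a proton restores the arene as phenol 17. The closest known reactions are PhI(OAc)2-mediated dearomatisations of phenols with capture by a tethered alcohol (spiroetherification, quinone monoketal formation) and para-alkoxylation of para-unsubstituted phenols by an external alcohol; the fused, rearomatising variant with a meta-tethered alcohol is not established. No stereocentre is formed or touched, because the carbinol C–O bond stays intact and oxygen, not carbon, is the reacting atom, so the threo relation of 14 becomes the trans relation of 17. The step needs site selectivity for C8a over C5, the other carbon that would close a six-membered ring: C8a is para to the phenol oxygen, where such cations are normally captured, while C5 is ortho and wedged between two oxygen substituents. Chemoselectivity rests on three features of 14: the tosylate makes the guaiacyl ring neither oxidisable nor nucleophilic, the pivalate removes the primary hydroxyl that could close an isomeric dioxane, and one equivalent of oxidant added slowly at high dilution limits a second oxidation of the more electron-rich product.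

Step 9
Reactants: 17 benzodioxan-6-ol
Product: 18 (2R,3R)-2-[3-methoxy-4-(tosyloxy)phenyl]-3-(pivaloyloxymethyl)-2,3-dihydro-1,4-benzodioxin-6-yl trifluoromethanesulfonate
Conditions: Tf2O, pyridine, CH2Cl2, −10 to 0 °C
Reagents that add atoms: trifluoromethanesulfonic anhydride, O=S(=O)(OS(=O)(=O)C(F)(F)F)C(F)(F)F
Why: Triflation of a phenol; pyridine takes up the acid, and neither the pivalate nor the tosylate reacts.

Step 10
Reactants: 18 aryl triflate; 19 methyl acrylate
Product: 20 methyl (E)-3-{(2R,3R)-2-[3-methoxy-4-(tosyloxy)phenyl]-3-(pivaloyloxymethyl)-2,3-dihydro-1,4-benzodioxin-6-yl}prop-2-enoate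
Conditions: Pd(OAc)2 (5 mol %), dppp, Et3N, DMF, 90 °C
Reagents that add atoms: none
Why: Heck reaction; zerovalent palladium inserts into the C6–OTf bond, syn carbopalladation at the unsubstituted carbon of 19 and syn β-hydride elimination give the E cinnamate, and the aryl tosylate is inert to this catalyst.

Step 11
Reactants: 20 protected cinnamate
Product: 21 (E)-3-[(2R,3R)-2-(4-hydroxy-3-methoxyphenyl)-3-(hydroxymethyl)-2,3-dihydro-1,4-benzodioxin-6-yl]prop-2-enoic acid
Conditions: KOH (2 M aq., excess), MeOH/THF, 60 °C, argon; then 1 M HCl, 0 °C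
Reagents that add atoms: potassium hydroxide, [K+].[OH-]
Why: Saponification and sulfonate hydrolysis; hydroxide cleaves the methyl ester and the pivalate at the acyl carbon and the aryl tosylate at sulfur, so both C–O bonds at the stereocentres stay intact, and acidification gives the free acid.

## Compound list

1 | 3-(benzyloxy)phenol | Oc1cccc(OCc2ccccc2)c1 | starting material
2 | bromoacetic acid | OC(=O)CBr | starting material
3 | 2-[3-(benzyloxy)phenoxy]acetic acid | OC(=O)COc1cccc(OCc2ccccc2)c1 | intermediate
4 | (S)-4-benzyloxazolidin-2-one | O=C1N[C@@H](Cc2ccccc2)CO1 | starting material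
5 | 2-[3-(benzyloxy)phenoxy]acetic pivalic anhydride | CC(C)(C)C(=O)OC(=O)COc1cccc(OCc2ccccc2)c1 | intermediate
6 | (S)-4-benzyl-3-{2-[3-(benzyloxy)phenoxy]acetyl}oxazolidin-2-one | O=C(COc1cccc(OCc2ccccc2)c1)N1[C@@H](Cc2ccccc2)COC1=O | intermediate
7 | vanillin | COc1cc(C=O)ccc1O | starting material
8 | 4-formyl-2-methoxyphenyl 4-methylbenzenesulfonate | COc1cc(C=O)ccc1OS(=O)(=O)c1ccc(C)cc1 | intermediate
9 | dibutylboron Z-enolate of 6 | CCCCB(CCCC)O/C(=C\Oc1cccc(OCc2ccccc2)c1)N1[C@@H](Cc2ccccc2)COC1=O | intermediate
10 | O-dibutylboryl derivative of 11 (boron aldolate) | COc1cc([C@@H](OB(CCCC)CCCC)[C@@H](C(=O)N2[C@@H](Cc3ccccc3)COC2=O)Oc2cccc(OCc3ccccc3)c2)ccc1OS(=O)(=O)c1ccc(C)cc1 | intermediate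
11 | (S)-4-benzyl-3-{(2S,3R)-2-[3-(benzyloxy)phenoxy]-3-hydroxy-3-[3-methoxy-4-(tosyloxy)phenyl]propanoyl}oxazolidin-2-one | COc1cc([C@@H](O)[C@@H](C(=O)N2[C@@H](Cc3ccccc3)COC2=O)Oc2cccc(OCc3ccccc3)c2)ccc1OS(=O)(=O)c1ccc(C)cc1 | intermediate
12 | (1R,2R)-2-[3-(benzyloxy)phenoxy]-1-[3-methoxy-4-(tosyloxy)phenyl]propane-1,3-diol | COc1cc([C@@H](O)[C@@H](CO)Oc2cccc(OCc3ccccc3)c2)ccc1OS(=O)(=O)c1ccc(C)cc1 | intermediate
13 | (2R,3R)-2-[3-(benzyloxy)phenoxy]-3-hydroxy-3-[3-methoxy-4-(tosyloxy)phenyl]propyl pivalate | COc1cc([C@@H](O)[C@@H](COC(=O)C(C)(C)C)Oc2cccc(OCc3ccccc3)c2)ccc1OS(=O)(=O)c1ccc(C)cc1 | intermediate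
14 | (2R,3R)-3-hydroxy-2-(3-hydroxyphenoxy)-3-[3-methoxy-4-(tosyloxy)phenyl]propyl pivalate | COc1cc([C@@H](O)[C@@H](COC(=O)C(C)(C)C)Oc2cccc(O)c2)ccc1OS(=O)(=O)c1ccc(C)cc1 | intermediate
15 | O-[acetoxy(phenyl)iodanyl] derivative of 14 (aryloxyiodane) | COc1cc([C@@H](O)[C@@H](COC(=O)C(C)(C)C)Oc2cccc(OI(OC(C)=O)c3ccccc3)c2)ccc1OS(=O)(=O)c1ccc(C)cc1 | intermediate
16 | 8aH-dienone tautomer of 17 (C6 ketone, sp3 C8a) | COc1cc([C@H]2OC3C=CC(=O)C=C3O[C@@H]2COC(=O)C(C)(C)C)ccc1OS(=O)(=O)c1ccc(C)cc1 | intermediate
17 | (2R,3R)-2-[3-methoxy-4-(tosyloxy)phenyl]-3-(pivaloyloxymethyl)-2,3-dihydro-1,4-benzodioxin-6-ol | COc1cc([C@H]2Oc3ccc(O)cc3O[C@@H]2COC(=O)C(C)(C)C)ccc1OS(=O)(=O)c1ccc(C)cc1 | intermediate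
18 | (2R,3R)-2-[3-methoxy-4-(tosyloxy)phenyl]-3-(pivaloyloxymethyl)-2,3-dihydro-1,4-benzodioxin-6-yl trifluoromethanesulfonate | COc1cc([C@H]2Oc3ccc(OS(=O)(=O)C(F)(F)F)cc3O[C@@H]2COC(=O)C(C)(C)C)ccc1OS(=O)(=O)c1ccc(C)cc1 | intermediate
19 | methyl acrylate | C=CC(=O)OC | starting material
20 | methyl (E)-3-{(2R,3R)-2-[3-methoxy-4-(tosyloxy)phenyl]-3-(pivaloyloxymethyl)-2,3-dihydro-1,4-benzodioxin-6-yl}prop-2-enoate | COc1cc([C@H]2Oc3ccc(/C=C/C(=O)OC)cc3O[C@@H]2COC(=O)C(C)(C)C)ccc1OS(=O)(=O)c1ccc(C)cc1 | intermediate
21 | (E)-3-[(2R,3R)-2-(4-hydroxy-3-methoxyphenyl)-3-(hydroxymethyl)-2,3-dihydro-1,4-benzodioxin-6-yl]prop-2-enoic acid | COc1cc([C@H]2Oc3ccc(/C=C/C(=O)O)cc3O[C@@H]2CO)ccc1O | target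

## Step count and risk

Total: 11 steps. Longest linear sequence: 10 steps from 1 (steps 1, 2 and 4 to 11); step 3 is a one-step branch from 7. Any minor diastereomer from step 4 still carries the auxiliary and should be separable at 11.

**Step 8 (key step, proposed new method).**
- Most likely to go wrong: further oxidation of 17, which is a hydroquinone monoether and more easily oxidised than 14, so that oxidant and product are consumed before 14 is used up. Closure at C5 and intermolecular coupling are the other failure paths.
- Fallback (known chemistry, palladium-catalysed intramolecular aryl ether formation): it sets out from 2, 4 and 8 and returns at 17. 5-(Benzyloxy)-2-bromophenol F1, which carries bromine at the future C8a, is alkylated with 2 as in step 1 to give 2-[5-(benzyloxy)-2-bromophenoxy]acetic acid F2. This is joined to 4 as in step 2 to give the bromo imide F3. The aldol with 8, the reduction and the pivaloylation (as in steps 4 to 6) then give the bromo aldol adduct F4, the bromo diol F5 and the bromo pivalate F6. The secondary hydroxyl of F6 is coupled with the aryl bromide (Pd(OAc)2, 2-(di-tert-butylphosphino)-1,1'-binaphthyl, Cs2CO3, toluene, 70 °C) to give the 6-benzyloxy benzodioxane F7. Hydrogenolysis as in step 7 gives 17.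

**Step 11.**
- Most likely to go wrong: the pivalate and the aryl tosylate cleave only on heating. Once the guaiacyl phenoxide is free, the C2–O1 bond can open reversibly to a quinone methide, helped by O1 being para to the acrylate, with erosion of the trans configuration or elimination toward C3.
- Fallback: it sets out from 18 and returns at 21. Suzuki–Miyaura coupling with potassium vinyltrifluoroborate (PdCl2(dppf), Et3N, n-PrOH, 80 °C) gives the 6-vinyl tosylate pivalate F8. Hydroxide cleavage is done at this stage, where O1 is para only to a vinyl group and a poorer leaving group, to give the 6-vinyl phenol alcohol F9. Cross-metathesis of F9 with acrylic acid (second-generation Hoveyda–Grubbs catalyst, RuCl2(SIMes)(=CH–C6H4-2-OiPr), CH2Cl2, 40 °C) gives 21 without any base on the finished molecule.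

**Step 10.**
- Most likely to go wrong: slow carbopalladation of the acrylate by the electron-rich arylpalladium species, with competing S–O cleavage of the triflate back to 17 or reduction to the arene.
- Fallback: it sets out from 18 and returns at 20. Reductive carbonylation (Pd(OAc)2, dppp, CO, Et3SiH, Et3N, DMF, 70 °C), in which CO insertion is fast, gives the 6-carbaldehyde F10. Horner–Wadsworth–Emmons olefination with trimethyl phosphonoacetate (LiCl, DBU, MeCN) gives 20.

**Step 5.**
- Most likely to go wrong: retro-aldol cleavage of the lithium aldolate under the basic hydride, or hydride attack at the ring carbonyl of the auxiliary.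
- Fallback: it sets out from 11 and returns at 12. Hydrolysis with LiOH/H2O2 (THF/H2O, 0 °C) gives the hydroxy acid F11, which is reduced with BH3·SMe2 (THF, 0 °C to rt) to 12.

## Further compounds

F1 | step 8 | 5-(benzyloxy)-2-bromophenol | Oc1cc(OCc2ccccc2)ccc1Br
F2 | step 8 | 2-[5-(benzyloxy)-2-bromophenoxy]acetic acid | OC(=O)COc1cc(OCc2ccccc2)ccc1Br
F3 | step 8 | (S)-4-benzyl-3-{2-[5-(benzyloxy)-2-bromophenoxy]acetyl}oxazolidin-2-one | O=C(COc1cc(OCc2ccccc2)ccc1Br)N1[C@@H](Cc2ccccc2)COC1=O
F4 | step 8 | (S)-4-benzyl-3-{(2S,3R)-2-[5-(benzyloxy)-2-bromophenoxy]-3-hydroxy-3-[3-methoxy-4-(tosyloxy)phenyl]propanoyl}oxazolidin-2-one | COc1cc([C@@H](O)[C@@H](C(=O)N2[C@@H](Cc3ccccc3)COC2=O)Oc2cc(OCc3ccccc3)ccc2Br)ccc1OS(=O)(=O)c1ccc(C)cc1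
F5 | step 8 | (1R,2R)-2-[5-(benzyloxy)-2-bromophenoxy]-1-[3-methoxy-4-(tosyloxy)phenyl]propane-1,3-diol | COc1cc([C@@H](O)[C@@H](CO)Oc2cc(OCc3ccccc3)ccc2Br)ccc1OS(=O)(=O)c1ccc(C)cc1
F6 | step 8 | (2R,3R)-2-[5-(benzyloxy)-2-bromophenoxy]-3-hydroxy-3-[3-methoxy-4-(tosyloxy)phenyl]propyl pivalate | COc1cc([C@@H](O)[C@@H](COC(=O)C(C)(C)C)Oc2cc(OCc3ccccc3)ccc2Br)ccc1OS(=O)(=O)c1ccc(C)cc1
F7 | step 8 | [(2R,3R)-7-(benzyloxy)-3-[3-methoxy-4-(tosyloxy)phenyl]-2,3-dihydro-1,4-benzodioxin-2-yl]methyl pivalate (benzyl ether of 17) | COc1cc([C@H]2Oc3ccc(OCc4ccccc4)cc3O[C@@H]2COC(=O)C(C)(C)C)ccc1OS(=O)(=O)c1ccc(C)cc1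
F8 | step 11 | [(2R,3R)-3-[3-methoxy-4-(tosyloxy)phenyl]-7-vinyl-2,3-dihydro-1,4-benzodioxin-2-yl]methyl pivalate | COc1cc([C@H]2Oc3ccc(C=C)cc3O[C@@H]2COC(=O)C(C)(C)C)ccc1OS(=O)(=O)c1ccc(C)cc1
F9 | step 11 | 4-[(2R,3R)-3-(hydroxymethyl)-6-vinyl-2,3-dihydro-1,4-benzodioxin-2-yl]-2-methoxyphenol | COc1cc([C@H]2Oc3ccc(C=C)cc3O[C@@H]2CO)ccc1O
F10 | step 10 | [(2R,3R)-7-formyl-3-[3-methoxy-4-(tosyloxy)phenyl]-2,3-dihydro-1,4-benzodioxin-2-yl]methyl pivalate | COc1cc([C@H]2Oc3ccc(C=O)cc3O[C@@H]2COC(=O)C(C)(C)C)ccc1OS(=O)(=O)c1ccc(C)cc1
F11 | step 5 | (2S,3R)-2-[3-(benzyloxy)phenoxy]-3-hydroxy-3-[3-methoxy-4-(tosyloxy)phenyl]propanoic acid | COc1cc([C@@H](O)[C@@H](C(=O)O)Oc2cccc(OCc3ccccc3)c2)ccc1OS(=O)(=O)c1ccc(C)cc1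
A1 | alternative 1 | methyl (E)-3-[4-hydroxy-3-(2-oxoethoxy)phenyl]prop-2-enoate | COC(=O)/C=C/c1ccc(O)c(OCC=O)c1
A2 | alternative 1 | 4-formyl-2-methoxyphenyl acetate (vanillin acetate) | COc1cc(C=O)ccc1OC(C)=O
A3 | alternative 1 | methyl (E)-3-[(2R,3S)-2-(4-acetoxy-3-methoxyphenyl)-3-formyl-2,3-dihydro-1,4-benzodioxin-6-yl]prop-2-enoate | COc1cc([C@H]2Oc3ccc(/C=C/C(=O)OC)cc3O[C@@H]2C=O)ccc1OC(C)=O
A4 | alternative 2 | methyl 2-[4-(tert-butyldimethylsilyloxy)-3-methoxyphenyl]-1,3-benzodioxole-5-carboxylate (racemic acetal) | COC(=O)c1ccc2OC(c3ccc(O[Si](C)(C)C(C)(C)C)c(OC)c3)Oc2c1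
A5 | alternative 2 | tert-butyl diazoacetate | CC(C)(C)OC(=O)C=[N+]=[N-]
A6 | alternative 2 | trans-2-[4-(tert-butyldimethylsilyloxy)-3-methoxyphenyl]-1,4-benzodioxane 3-tert-butyl 6-methyl diester (route numbering, aryl carbon R) | COc1cc([C@H]2Oc3ccc(C(=O)OC)cc3O[C@@H]2C(=O)OC(C)(C)C)ccc1O[Si](C)(C)C(C)(C)C
A7 | alternative 3 | (2R)-3-tert-butoxy-2-[5-(1,3-dioxolan-2-yl)-2-hydroxyphenoxy]-1-(4-hydroxy-3-methoxyphenyl)propan-1-ol (either C1 epimer) | COc1cc(C(O)[C@@H](COC(C)(C)C)Oc2cc(C3OCCO3)ccc2O)ccc1O
A8 | alternative 3 | 4-[(2R,3R)-3-(tert-butoxymethyl)-6-(1,3-dioxolan-2-yl)-2,3-dihydro-1,4-benzodioxin-2-yl]-2-methoxyphenol | COc1cc([C@H]2Oc3ccc(C4OCCO4)cc3O[C@@H]2COC(C)(C)C)ccc1O
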